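**Retrosynthetic overview**
1. Succinimide last: Evans syn-aldol of C12 aldehyde 22 with cyanopropanoyl oxazolidinone 25, then nitrile hydration and imide closure (sets C12, C13).
2. Ring B by ring expansion: Pd(II) oxidative semipinacol shift of the 1-vinylcyclopentanol 17 (trans-hydrindane) to the 2-methylenecyclohexanone 18 (C7=O, C8=CH2); then Luche reduction and acetylation.
3. Ring A and the cyclopentenone formed together: intramolecular Pauson–Khand reaction of enyne 14 (sets C9, C10), then α-face hydrogenation (sets C5).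
4. Enyne 14: acetylide SN2 on the triflate of dichloro alcohol 6, then Zr-catalysed carboalumination/oxirane opening (E-alkene, C11–C12).
5. Chlorides first: catalytic enantioselective anti-dichlorination of Z-allylic alcohol 5, built from 3-chloro-3-methylbutyne, TMS-acetylene and formaldehyde.

Assumption: the target is taken exactly as the given SMILES (labdane numbering: 2α,3β-dichloro, 5α-H, 7β-OAc, 9α-H, 10β-Me, 12S, 13R); positions in the bicyclic compounds are quoted in labdane numbering.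
Assumption: in step 3 the enantiomer of the chiral Schiff-base ligand that gives the (2R,3R) dichloride is used.

**Step 1**
Reactants: 1 3-chloro-3-methylbut-1-yne; 2 ethynyltrimethylsilane
Product: 4 4,4-dimethyl-6-(trimethylsilyl)hexa-2,5-diyn-1-ol, via bromomagnesium acetylide 3 (not isolated)
Conditions: 2 (2.2 equiv), EtMgBr (2.2 equiv), THF, 0 °C→rt; CuCl (5 mol %), 1, rt→40 °C; then (CH2O)n, 45 °C; aq. work-up
Reagents that add atoms: formaldehyde (from paraformaldehyde), C=O
Why: Cu(I)-catalysed coupling of a tertiary propargylic chloride with an alkynyl Grignard gives the gem-dimethyl 1,4-diyne as its terminal acetylide, which adds to formaldehyde in the same flask; no stereocentre.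

**Step 2**
Reactants: 4 4,4-dimethyl-6-(trimethylsilyl)hexa-2,5-diyn-1-ol
Product: 5 (Z)-4,4-dimethyl-6-(trimethylsilyl)hex-2-en-5-yn-1-ol
Conditions: H2 (1 atm), Lindlar catalyst, quinoline, EtOAc, rt
Reagents that add atoms: none
Why: Lindlar semi-hydrogenation is syn and prefers the propargylic-alcohol alkyne over the silyl-capped neopentyl alkyne, giving the Z-alkene that anti-dichlorination converts into the threo (ring-trans) dichloride.

**Step 3**
Reactants: 5 (Z)-4,4-dimethyl-6-(trimethylsilyl)hex-2-en-5-yn-1-ol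
Product: 6 (2R,3R)-2,3-dichloro-4,4-dimethyl-6-(trimethylsilyl)hex-5-yn-1-ol
Conditions: t-BuOCl (1.2 equiv), ClTi(Oi-Pr)3 (1.1 equiv), chiral tridentate Schiff-base ligand (20 mol %), hexanes, −20 °C
Reagents that add atoms: tert-butyl hypochlorite, CC(C)(C)OCl; chlorotitanium triisopropoxide, CC(C)O[Ti](Cl)(OC(C)C)OC(C)C
Why: Ti/chiral Schiff-base-catalysed enantioselective dichlorination of allylic alcohols: the alcohol-bound Ti complex controls chloronium formation and chloride delivery, anti addition to the Z-alkene fixes the 2,3-relationship and the ligand the absolute sense (C2, C3).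

**Step 4**
Reactants: 6 (2R,3R)-2,3-dichloro-4,4-dimethyl-6-(trimethylsilyl)hex-5-yn-1-ol; 7 acetylene
Product: 9 (4R,5R)-4,5-dichloro-3,3-dimethyl-1-(trimethylsilyl)octa-1,7-diyne, via triflate 8 (not isolated)
Conditions: Tf2O, 2,6-lutidine, CH2Cl2, −78 °C; then HC≡CLi (from 7, n-BuLi), THF/DMPU, −78→−30 °C
Reagents that add atoms: triflic anhydride, O=S(=O)(OS(=O)(=O)C(F)(F)F)C(F)(F)F (atoms in 8 only)
Why: SN2 alkynylation of a primary triflate by lithium acetylide at low temperature outruns E2 and leaves both C–Cl stereocentres untouched.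

**Step 5**
Reactants: 9 (4R,5R)-4,5-dichloro-3,3-dimethyl-1-(trimethylsilyl)octa-1,7-diyne; 10 oxirane
Product: 12 (3E,6R,7R)-6,7-dichloro-4,8,8-trimethyl-10-(trimethylsilyl)dec-3-en-9-yn-1-ol, via alkenylalane 11 (not isolated)
Conditions: Me3Al (2.5 equiv), Cp2ZrCl2 (25 mol %), CH2Cl2, 0 °C→rt; n-BuLi, THF, −78 °C; 10, −78→0 °C; aq. Rochelle salt
Reagents that add atoms: trimethylaluminium, C[Al](C)C
Why: Negishi Zr-catalysed carboalumination is a syn, regioselective methyl-alumination of the free terminal alkyne (the hindered silyl alkyne is inert), and the derived alanate opens oxirane with retention, giving the E-trisubstituted alkene with C11–C12.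

**Step 6**
Reactants: 12 (3E,6R,7R)-6,7-dichloro-4,8,8-trimethyl-10-(trimethylsilyl)dec-3-en-9-yn-1-ol
Product: 14 tert-butyl{[(3E,6R,7R)-6,7-dichloro-4,8,8-trimethyldec-3-en-9-yn-1-yl]oxy}dimethylsilane, via bis-silyl ether 13 (not isolated)
Conditions: TBSCl, imidazole, DMF, rt; then MeOH, K2CO3, rt
Reagents that add atoms: tert-butyldimethylsilyl chloride, CC(C)(C)[Si](C)(C)Cl
Why: Standard O-silylation followed by base-catalysed methanolysis of the C(sp)–SiMe3 bond, which leaves the TBS ether intact.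

**Step 7**
Reactants: 14 tert-butyl{[(3E,6R,7R)-6,7-dichloro-4,8,8-trimethyldec-3-en-9-yn-1-yl]oxy}dimethylsilane
Product: 15 (1R,5R,6R,7aR)-1-[2-(tert-butyldimethylsilyloxy)ethyl]-5,6-dichloro-4,4,7a-trimethyl-1,4,5,6,7,7a-hexahydro-2H-inden-2-one
Conditions: Co2(CO)8 (20 mol %), tetramethylthiourea (60 mol %), CO (1 atm), PhMe, 70 °C
Reagents that add atoms: carbon monoxide, [C-]#[O+]
Why: Intramolecular Pauson–Khand [2+2+1] (stepwise via a cobaltacycle) forms ring A, the cyclopentenone and quaternary C10; suprafacial addition to the E-alkene puts C11 cis to the C10 methyl (C9), and the chair-like tether with both C–Cl bonds equatorial selects the alkene face (10β-Me).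

**Step 8**
Reactants: 15 (1R,5R,6R,7aR)-1-[2-(tert-butyldimethylsilyloxy)ethyl]-5,6-dichloro-4,4,7a-trimethyl-1,4,5,6,7,7a-hexahydro-2H-inden-2-one
Product: 16 (1R,3aR,5R,6R,7aS)-1-[2-(tert-butyldimethylsilyloxy)ethyl]-5,6-dichloro-4,4,7a-trimethyloctahydro-2H-inden-2-one
Conditions: H2 (3 atm), 10 % Pd/C, EtOAc, rt
Reagents that add atoms: none
Why: Heterogeneous hydrogenation delivers H2 to the enone from the α face, opposite the two axial β-methyls (C4, C10) and the β side chain, giving the trans ring fusion (5α-H); secondary alkyl chlorides survive.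

**Step 9**
Reactants: 16 (1R,3aR,5R,6R,7aS)-1-[2-(tert-butyldimethylsilyloxy)ethyl]-5,6-dichloro-4,4,7a-trimethyloctahydro-2H-inden-2-one
Product: 17 (1R,2R,3aR,5R,6R,7aS)-1-[2-(tert-butyldimethylsilyloxy)ethyl]-5,6-dichloro-2-ethenyl-4,4,7a-trimethyloctahydro-1H-inden-2-ol (major C2 epimer)
Conditions: CH2=CHMgBr, CeCl3, THF, −78 °C; aq. work-up
Reagents that add atoms: vinylmagnesium bromide, C=C[Mg]Br
Why: Organocerium 1,2-addition suppresses enolisation of the cyclopentanone; attack anti to the angular methyl gives mainly the drawn epimer, but the carbinol carbon becomes sp2 in step 10, so both epimers converge.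

**Step 10**
Reactants: 17 (1R,2R,3aR,5R,6R,7aS)-1-[2-(tert-butyldimethylsilyloxy)ethyl]-5,6-dichloro-2-ethenyl-4,4,7a-trimethyloctahydro-1H-inden-2-ol
Product: 18 12-(tert-butyldimethylsilyloxy)-2α,3β-dichloro-13,14,15,16-tetranorlabd-8(17)-en-7-one
Conditions: [Pd(MeCN)4](BF4)2 (10 mol %), 1,4-benzoquinone (1.5 equiv), 2,6-di-tert-butyl-4-methylpyridine (20 mol %), THF/HFIP (4:1), 0 °C→rt
Reagents that add atoms: none
Why: Proposed new method: Pd(II)-catalysed oxidative semipinacol ring expansion of an unstrained 1-vinylcyclopentanol; cationic Pd(II) activates the vinyl group, the antiperiplanar, more substituted C7–C9 bond migrates to the internal vinyl carbon with retention at C9 as the carbinol collapses to the ketone, β-hydride elimination of the α-(palladiomethyl) ketone gives the exocyclic enone and benzoquinone reoxidises Pd(0), the driving force being C=O formation plus relief of trans-hydrindane strain; the closest known reaction is the Pd(II)-mediated ring expansion of strained 1-vinylcyclobutanols to 2-methylenecyclopentanones.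

**Step 11**
Reactants: 18 12-(tert-butyldimethylsilyloxy)-2α,3β-dichloro-13,14,15,16-tetranorlabd-8(17)-en-7-one
Product: 19 12-(tert-butyldimethylsilyloxy)-2α,3β-dichloro-13,14,15,16-tetranorlabd-8(17)-en-7β-ol
Conditions: NaBH4, CeCl3·7H2O, MeOH, −78→−20 °C
Reagents that add atoms: none
Why: Luche 1,2-reduction of the exocyclic enone; axial hydride delivery from the open α face gives the equatorial 7β-alcohol (C7).

**Step 12**
Reactants: 19 12-(tert-butyldimethylsilyloxy)-2α,3β-dichloro-13,14,15,16-tetranorlabd-8(17)-en-7β-ol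
Product: 21 7β-acetoxy-2α,3β-dichloro-13,14,15,16-tetranorlabd-8(17)-en-12-ol, via TBS ether acetate 20 (not isolated)
Conditions: Ac2O, pyridine, DMAP (cat.), 0 °C→rt; MeOH quench; then HF·pyridine, THF, 0 °C→rt
Reagents that add atoms: acetic anhydride, CC(=O)OC(C)=O
Why: DMAP-catalysed acetylation of the secondary alcohol followed by fluoride cleavage of the primary TBS ether, which does not touch the acetate.

**Step 13**
Reactants: 21 7β-acetoxy-2α,3β-dichloro-13,14,15,16-tetranorlabd-8(17)-en-12-ol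
Product: 22 7β-acetoxy-2α,3β-dichloro-13,14,15,16-tetranorlabd-8(17)-en-12-al
Conditions: Dess–Martin periodinane, pyridine, CH2Cl2, 0 °C→rt
Reagents that add atoms: none
Why: Dess–Martin oxidation of the primary alcohol to the aldehyde under near-neutral conditions that spare the allylic acetate and the alkene.

**Step 14**
Reactants: 23 3-cyanopropanoic acid
Product: 25 (R)-4-benzyl-3-(3-cyanopropanoyl)oxazolidin-2-one, via mixed pivalic anhydride 24 (not isolated)
Conditions: PivCl, Et3N, THF, −20 °C; then (R)-4-benzyloxazolidin-2-one, LiCl, −20 °C→rt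
Reagents that add atoms: (R)-4-benzyloxazolidin-2-one, O=C1N[C@H](Cc2ccccc2)CO1; pivaloyl chloride, CC(C)(C)C(Cl)=O (atoms in 24 only)
Why: Mixed-anhydride N-acylation of the Evans auxiliary; the nitrile is inert and serves as a masked primary amide.

**Step 15**
Reactants: 22 7β-acetoxy-2α,3β-dichloro-13,14,15,16-tetranorlabd-8(17)-en-12-al; 25 (R)-4-benzyl-3-(3-cyanopropanoyl)oxazolidin-2-one
Product: 26 (R)-4-benzyl-3-[(2R,3S)-2-(cyanomethyl)-3-hydroxy-4-(7β-acetoxy-2α,3β-dichloro-11,12,13,14,15,16-hexanorlabd-8(17)-en-9-yl)butanoyl]oxazolidin-2-one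
Conditions: 25, n-Bu2BOTf, i-Pr2NEt, CH2Cl2, −78→0 °C; then 22, −78→0 °C; pH 7 buffer, MeOH, H2O2, 0 °C
Reagents that add atoms: none
Why: Evans syn-aldol through the Z-boron enolate and a Zimmerman–Traxler transition state; the (R)-auxiliary sets 12S and 13R irrespective of the remote ring stereocentres.

**Step 16**
Reactants: 26 (R)-4-benzyl-3-[(2R,3S)-2-(cyanomethyl)-3-hydroxy-4-(7β-acetoxy-2α,3β-dichloro-11,12,13,14,15,16-hexanorlabd-8(17)-en-9-yl)butanoyl]oxazolidin-2-one
Product: 28 Haterumaimide A, via primary amide 27 (not isolated)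
Conditions: [PtH{(PMe2O)2H}(PMe2OH)] (5 mol %), EtOH/H2O (4:1), 70 °C; concentrate; then DBU (1.1 equiv), CH2Cl2, 0 °C→rt
Reagents that add atoms: water, O
Why: Neutral Pt-catalysed nitrile hydration gives the primary amide, whose nitrogen then acylates intramolecularly (5-exo-trig) at the activated N-acyl carbonyl, closing the succinimide and expelling the auxiliary without touching the acetate.

**Compound list**
1 | 3-chloro-3-methylbut-1-yne | C#CC(C)(C)Cl | starting material
2 | ethynyltrimethylsilane | C#C[Si](C)(C)C | starting material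
3 | bromo[3,3-dimethyl-5-(trimethylsilyl)penta-1,4-diyn-1-yl]magnesium | Br[Mg]C#CC(C)(C)C#C[Si](C)(C)C | intermediate
4 | 4,4-dimethyl-6-(trimethylsilyl)hexa-2,5-diyn-1-ol | OCC#CC(C)(C)C#C[Si](C)(C)C | intermediate
5 | (Z)-4,4-dimethyl-6-(trimethylsilyl)hex-2-en-5-yn-1-ol | OC/C=C\C(C)(C)C#C[Si](C)(C)C | intermediate
6 | (2R,3R)-2,3-dichloro-4,4-dimethyl-6-(trimethylsilyl)hex-5-yn-1-ol | C[Si](C)(C)C#CC(C)(C)[C@@H](Cl)[C@H](Cl)CO | intermediate
7 | acetylene | C#C | starting material
8 | (2R,3R)-2,3-dichloro-4,4-dimethyl-6-(trimethylsilyl)hex-5-yn-1-yl triflate | C[Si](C)(C)C#CC(C)(C)[C@@H](Cl)[C@H](Cl)COS(=O)(=O)C(F)(F)F | intermediate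
9 | (4R,5R)-4,5-dichloro-3,3-dimethyl-1-(trimethylsilyl)octa-1,7-diyne | C[Si](C)(C)C#CC(C)(C)[C@@H](Cl)[C@H](Cl)CC#C | intermediate
10 | oxirane | C1CO1 | starting material
11 | dimethyl[(1E,4R,5R)-4,5-dichloro-2,6,6-trimethyl-8-(trimethylsilyl)oct-1-en-7-yn-1-yl]alane | C[Si](C)(C)C#CC(C)(C)[C@@H](Cl)[C@H](Cl)C/C(C)=C/[Al](C)C | intermediate
12 | (3E,6R,7R)-6,7-dichloro-4,8,8-trimethyl-10-(trimethylsilyl)dec-3-en-9-yn-1-ol | C[Si](C)(C)C#CC(C)(C)[C@@H](Cl)[C@H](Cl)C/C(C)=C/CCO | intermediate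
13 | TBS ether of 12 (silyl alkyne still in place) | C[Si](C)(C)C#CC(C)(C)[C@@H](Cl)[C@H](Cl)C/C(C)=C/CCO[Si](C)(C)C(C)(C)C | intermediate
14 | tert-butyl{[(3E,6R,7R)-6,7-dichloro-4,8,8-trimethyldec-3-en-9-yn-1-yl]oxy}dimethylsilane | C#CC(C)(C)[C@@H](Cl)[C@H](Cl)C/C(C)=C/CCO[Si](C)(C)C(C)(C)C | intermediate
15 | (1R,5R,6R,7aR)-1-[2-(tert-butyldimethylsilyloxy)ethyl]-5,6-dichloro-4,4,7a-trimethyl-1,4,5,6,7,7a-hexahydro-2H-inden-2-one | O=C1C=C2C(C)(C)[C@@H](Cl)[C@H](Cl)C[C@]2(C)[C@H]1CCO[Si](C)(C)C(C)(C)C | intermediate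
16 | (1R,3aR,5R,6R,7aS)-1-[2-(tert-butyldimethylsilyloxy)ethyl]-5,6-dichloro-4,4,7a-trimethyloctahydro-2H-inden-2-one (trans-fused) | O=C1C[C@H]2C(C)(C)[C@@H](Cl)[C@H](Cl)C[C@]2(C)[C@H]1CCO[Si](C)(C)C(C)(C)C | intermediate
17 | (1R,2R,3aR,5R,6R,7aS)-1-[2-(tert-butyldimethylsilyloxy)ethyl]-5,6-dichloro-2-ethenyl-4,4,7a-trimethyloctahydro-1H-inden-2-ol | C=C[C@]1(O)C[C@H]2C(C)(C)[C@@H](Cl)[C@H](Cl)C[C@]2(C)[C@H]1CCO[Si](C)(C)C(C)(C)C | intermediate
18 | 12-(tert-butyldimethylsilyloxy)-2α,3β-dichloro-13,14,15,16-tetranorlabd-8(17)-en-7-one | C=C1C(=O)C[C@H]2C(C)(C)[C@@H](Cl)[C@H](Cl)C[C@]2(C)[C@H]1CCO[Si](C)(C)C(C)(C)C | intermediate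
19 | 12-(tert-butyldimethylsilyloxy)-2α,3β-dichloro-13,14,15,16-tetranorlabd-8(17)-en-7β-ol | C=C1[C@@H](O)C[C@H]2C(C)(C)[C@@H](Cl)[C@H](Cl)C[C@]2(C)[C@H]1CCO[Si](C)(C)C(C)(C)C | intermediate
20 | 7β-acetoxy-12-(tert-butyldimethylsilyloxy)-2α,3β-dichloro-13,14,15,16-tetranorlabd-8(17)-ene | C=C1[C@@H](OC(C)=O)C[C@H]2C(C)(C)[C@@H](Cl)[C@H](Cl)C[C@]2(C)[C@H]1CCO[Si](C)(C)C(C)(C)C | intermediate
21 | 7β-acetoxy-2α,3β-dichloro-13,14,15,16-tetranorlabd-8(17)-en-12-ol | C=C1[C@@H](OC(C)=O)C[C@H]2C(C)(C)[C@@H](Cl)[C@H](Cl)C[C@]2(C)[C@H]1CCO | intermediate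
22 | 7β-acetoxy-2α,3β-dichloro-13,14,15,16-tetranorlabd-8(17)-en-12-al | C=C1[C@@H](OC(C)=O)C[C@H]2C(C)(C)[C@@H](Cl)[C@H](Cl)C[C@]2(C)[C@H]1CC=O | intermediate
23 | 3-cyanopropanoic acid | N#CCCC(=O)O | starting material
24 | 3-cyanopropanoic pivalic anhydride | N#CCCC(=O)OC(=O)C(C)(C)C | intermediate
25 | (R)-4-benzyl-3-(3-cyanopropanoyl)oxazolidin-2-one | N#CCCC(=O)N1[C@H](Cc2ccccc2)COC1=O | intermediate
26 | Evans syn-aldol adduct (12S,13R; nitrile) | C=C1[C@@H](OC(C)=O)C[C@H]2C(C)(C)[C@@H](Cl)[C@H](Cl)C[C@]2(C)[C@H]1C[C@H](O)[C@@H](CC#N)C(=O)N1[C@H](Cc2ccccc2)COC1=O | intermediate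
27 | primary amide of 26 (nitrile hydrated) | C=C1[C@@H](OC(C)=O)C[C@H]2C(C)(C)[C@@H](Cl)[C@H](Cl)C[C@]2(C)[C@H]1C[C@H](O)[C@@H](CC(N)=O)C(=O)N1[C@H](Cc2ccccc2)COC1=O | intermediate
28 | Haterumaimide A | C=C1[C@@H](OC(C)=O)C[C@H]2C(C)(C)[C@@H](Cl)[C@H](Cl)C[C@]2(C)[C@H]1C[C@H](O)[C@H]1CC(=O)NC1=O | target

**Step count**
Total: 16 steps. Longest linear sequence: 15 (steps 1–13, 15, 16); step 14 is a one-step side branch.

**Three steps most likely to fail**

Step 10 (the proposed new Pd(II) ring expansion). Without ring strain the migration may be slow, and Pd(II) could instead cause 1,3-transposition of the tertiary allylic alcohol or isomerise the product enone. The fallback uses known chemistry, sets out from 17 and comes back at 18. Hydroxyl-directed epoxidation of the vinyl group (VO(acac)2, t-BuOOH) gives the epoxy alcohol F1. BF3·OEt2 at −78 °C then effects the established semipinacol rearrangement of a 2,3-epoxy alcohol, with the same C9 migration and ring expansion, to the β-hydroxymethyl ketone F2. MsCl/Et3N gives the mesylate F3, and DBU eliminates methanesulfonic acid to give 18.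

Step 7 (Pauson–Khand reaction of a 1,7-enyne with a trisubstituted alkene). Such alkenes insert slowly, so the yield may be poor.

Step 3 (enantioselective dichlorination). The neopentyl Z-allylic alcohol is a hindered substrate for this catalyst system, and the ee may be insufficient. The fallback sets out from 5 and comes back at 6. Racemic anti-dichlorination with Et4NCl3 (CH2Cl2, −78→0 °C) gives 6 together with its enantiomer F4, and the two are separated by preparative chiral SFC at this early, small-molecule stage.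

**Further compounds**
F1 | step 10 | 17 with the vinyl group converted into an oxiran-2-yl group (epoxide carbon as a mixture) | C1OC1[C@]2(O)C[C@H]3C(C)(C)[C@@H](Cl)[C@H](Cl)C[C@]3(C)[C@H]2CCO[Si](C)(C)C(C)(C)C
F2 | step 10 | 12-(tert-butyldimethylsilyloxy)-2α,3β-dichloro-17-hydroxy-13,14,15,16-tetranorlabdan-7-one (C8 epimers) | OCC1C(=O)C[C@H]2C(C)(C)[C@@H](Cl)[C@H](Cl)C[C@]2(C)[C@H]1CCO[Si](C)(C)C(C)(C)C
F3 | step 10 | 17-methanesulfonate of F2 | CS(=O)(=O)OCC1C(=O)C[C@H]2C(C)(C)[C@@H](Cl)[C@H](Cl)C[C@]2(C)[C@H]1CCO[Si](C)(C)C(C)(C)C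
F4 | step 3 | (2S,3S)-2,3-dichloro-4,4-dimethyl-6-(trimethylsilyl)hex-5-yn-1-ol | C[Si](C)(C)C#CC(C)(C)[C@H](Cl)[C@@H](Cl)CO
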